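Of the five hydroxyl-type oxygens of the flavonol, only those on C7 (ring A) and C4' (ring B) are sulfate esters. The plan cuts exactly these two aryl C–O bonds. Both carbons travel as C–Br while the chromone is assembled, so O3, O5 and O3' can all be benzylated without any site selection. One pot of twofold Miyaura borylation and perborate oxidation then converts 7,4'-dibromide 13, which bears benzyloxy groups at C3, C5 and C3', into diol 15. Its two free phenols are the sulfation sites. Sulfation, hydrogenolysis and cation exchange finish the synthesis.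

Key step: step 5

Remark 1: the target has no stereocentre, axis or other stereogenic element and is achiral, so no enantiomer has to be selected and no step has to control configuration.
Remark 2: Weinreb amide 5 is taken as a catalogue compound, sulfate salts are drawn as separated ions, and free acid 19 is expected to hydrolyse easily, so it should be handled cold and stored frozen and dry.

Step 1
Reactants: 1 4-bromo-3-hydroxybenzoic acid
Product: 3 3-(benzyloxy)-4-bromobenzoic acid, via benzyl 3-(benzyloxy)-4-bromobenzoate 2 (not isolated)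
Conditions: BnBr (2.3 equiv), K2CO3, DMF, 60 °C; then 2 M NaOH, THF–MeOH, 50 °C; MTBE wash; 1 M HCl to pH 2
Reagents that add atoms: benzyl bromide BrCc1ccccc1; sodium hydroxide [Na+].[OH-] (acid oxygen of 3)
Why: Williamson O-alkylation of phenoxide and carboxylate, followed by saponification of the only ester, should give the ether acid, which acid–base extraction frees from neutral benzyl residues; the aryl bromide is inert to both operations.

Step 2
Reactants: 4 1-bromo-3,5-difluorobenzene; 5 2-(benzyloxy)-N-methoxy-N-methylacetamide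
Product: 7 2-(benzyloxy)-1-(4-bromo-2,6-difluorophenyl)ethan-1-one, via (4-bromo-2,6-difluorophenyl)lithium 6 (not isolated)
Conditions: LDA (1.05 equiv), THF, −78 °C; then 5 (1.1 equiv), −78 °C; 1 M HCl quench at −78 °C
Reagents that add atoms: lithium diisopropylamide [Li+].CC(C)[N-]C(C)C (lithium of 6 only)
Why: In this directed ortho-lithiation and Weinreb ketone synthesis, LDA removes the most acidic C–H, the one between the two fluorines, without touching C–Br, and the aryllithium adds only once because the N-methoxy chelate holds the tetrahedral adduct until the cold acid quench.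

Step 3
Reactants: 3 3-(benzyloxy)-4-bromobenzoic acid; 7 2-(benzyloxy)-1-(4-bromo-2,6-difluorophenyl)ethan-1-one
Product: 10 2-(benzyloxy)-1-[3-(benzyloxy)-4-bromophenyl]-3-(4-bromo-2,6-difluorophenyl)propane-1,3-dione, via 3-(benzyloxy)-4-bromobenzoyl chloride 8 (not isolated), via lithium (Z)-2-(benzyloxy)-1-(4-bromo-2,6-difluorophenyl)ethenolate 9 (not isolated)
Conditions: 3, (COCl)2, cat. DMF, CH2Cl2, 0 °C → rt, evaporate; separately 7, LiHMDS (2.2 equiv), THF, −78 °C; then 8 in THF, −78 → −20 °C; 1 M HCl
Reagents that add atoms: oxalyl chloride O=C(Cl)C(=O)Cl (chlorine of 8 only); lithium hexamethyldisilazide [Li+].C[Si](C)(C)[N-][Si](C)(C)C (lithium of 9 only)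
Why: This is a Claisen-type C-acylation of a chelated ketone lithium enolate with an unhindered aroyl chloride, in which the second equivalent of base deprotonates the acidic product so that the diketonate is the thermodynamic sink; the C2 centre of 10 is racemic, labile and lost in step 4.

Step 4
Reactants: 10 2-(benzyloxy)-1-[3-(benzyloxy)-4-bromophenyl]-3-(4-bromo-2,6-difluorophenyl)propane-1,3-dione; 11 benzyl alcohol
Product: 13 3,5-bis(benzyloxy)-2-[3-(benzyloxy)-4-bromophenyl]-7-bromo-4H-chromen-4-one, via 5-fluoro-7,4'-dibromoflavonol dibenzyl ether 12 (not isolated)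
Conditions: KOtBu (1.05 equiv), DMF, 0 → 50 °C; then 0 °C, 11 (1.3 equiv)/KOtBu (1.2 equiv) premixed in THF, → rt
Reagents that add atoms: none
Why: Two addition–elimination SNAr reactions occur on carbonyl-activated C–F bonds: the ring-B-side diketonate oxygen closes the six-membered pyranone on either of the two equivalent ortho fluorines, and benzyloxide then replaces 5-F, which is ortho to C4=O and leaves far faster than 7-Br; if the order inverted, both sequences would still end at 13.

Step 5
Reactants: 13 3,5-bis(benzyloxy)-2-[3-(benzyloxy)-4-bromophenyl]-7-bromo-4H-chromen-4-one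
Product: 15 3,5-bis(benzyloxy)-2-[3-(benzyloxy)-4-hydroxyphenyl]-7-hydroxy-4H-chromen-4-one (3,5,3'-tri-O-benzylquercetin), via 7,4'-bis(pinacol boronate) 14 (not isolated)
Conditions: B2pin2 (2.6 equiv), Pd(dppf)Cl2·CH2Cl2 (5 mol %), KOAc (6 equiv), 1,4-dioxane, 85 °C; then THF–H2O, NaBO3·4H2O (8 equiv), 0 °C → rt; aq. NH4Cl
Reagents that add atoms: bis(pinacolato)diboron CC1(C)OB(OC1(C)C)B1OC(C)(C)C(C)(C)O1 (boronate groups of 14 only); sodium perborate [Na+].[Na+].O[B-]1(O)OO[B-](O)(O)OO1 (O7 and O4' of 15)
Why: Pd(0) inserts into C7–Br and C4'–Br, both para to the electron-poor pyranone (C7 through C4a to C4=O, C4' through C1' to C2), acetate replaces bromide on palladium and draws a Bpin unit across from the diboron, and reductive elimination leaves bis(boronate) 14. Hydroperoxide released by perborate then adds to each boron and the aryl group shifts from boron to oxygen, so that after hydrolysis of the aryl borate each new hydroxyl sits on the carbon that carried bromine. The reaction type is the Miyaura borylation of aryl bromides followed by the standard oxidative ipso-hydroxylation of arylboronates, here run at two sites of one molecule. No ring is closed and no stereocentre is created. The step needs chemoselectivity and positional fidelity: the two C(sp2)–Br bonds are the only sites open to Pd(0) because C5–F has already been exchanged and benzyl ethers are inert, while potassium acetate is too weak a base to start Suzuki coupling of 14 with 13 or to open the pyranone at C2. A chelating ligand, moderate temperature and excess diboron should keep transmetalation ahead of acetate-assisted C–H arylation of the neighbouring 3'-O-benzyl ring, and surplus perborate also destroys leftover diboron.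

Step 6
Reactants: 15 3,5,3'-tri-O-benzylquercetin
Product: 17 disodium 3,5,3'-tri-O-benzylquercetin 7,4'-disulfate, via bis(pyridinium) disulfate 16 (not isolated)
Conditions: SO3·pyridine (6 equiv), pyridine, rt → 40 °C; then aq. NaHCO3 to pH 8; C18 silica, H2O → MeOH
Reagents that add atoms: sulfur trioxide–pyridine complex O=S(=O)([O-])[n+]1ccccc1; sodium hydrogencarbonate [Na+].OC([O-])=O
Why: In this O-sulfation of phenols with a sulfur trioxide–amine complex, 15 offers only the hydroxyls at C7 and C4', so excess reagent can be used without site selection, and bicarbonate exchange should give a neutral sodium salt that can be chromatographed free of pyridine.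

Step 7
Reactants: 17 disodium 3,5,3'-tri-O-benzylquercetin 7,4'-disulfate
Product: 19 3',5-dihydroxy-4',7-bis(sulfooxy)flavonol (quercetin 7,4'-bis(hydrogen sulfate)), via disodium quercetin 7,4'-disulfate 18 (not isolated)
Conditions: H2 (1 atm), 10% Pd/C, MeOH–H2O, rt; filter, strip MeOH below 20 °C; Dowex 50WX8 (H+ form), H2O, 4 °C; freeze-dry
Reagents that add atoms: none
Why: Catalytic hydrogenolysis cleaves the three benzylic C–O bonds while aryl sulfate monoester anions and the tetrasubstituted C2=C3 bond are inert at 1 atm, and strong-acid cation exchange in cold water then swaps sodium for protons, leaving volatile toluene as the only organic by-product.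

Compound list
1 | 4-bromo-3-hydroxybenzoic acid | O=C(O)c1ccc(Br)c(O)c1 | starting material
2 | benzyl 3-(benzyloxy)-4-bromobenzoate | O=C(OCc1ccccc1)c1ccc(Br)c(OCc2ccccc2)c1 | intermediate
3 | 3-(benzyloxy)-4-bromobenzoic acid | O=C(O)c1ccc(Br)c(OCc2ccccc2)c1 | intermediate
4 | 1-bromo-3,5-difluorobenzene | Fc1cc(F)cc(Br)c1 | starting material
5 | 2-(benzyloxy)-N-methoxy-N-methylacetamide | CON(C)C(=O)COCc1ccccc1 | starting material
6 | (4-bromo-2,6-difluorophenyl)lithium | [Li]c1c(F)cc(Br)cc1F | intermediate
7 | 2-(benzyloxy)-1-(4-bromo-2,6-difluorophenyl)ethan-1-one | O=C(COCc1ccccc1)c1c(F)cc(Br)cc1F | intermediate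
8 | 3-(benzyloxy)-4-bromobenzoyl chloride | O=C(Cl)c1ccc(Br)c(OCc2ccccc2)c1 | intermediate
9 | lithium (Z)-2-(benzyloxy)-1-(4-bromo-2,6-difluorophenyl)ethenolate | [Li]O/C(=C\OCc1ccccc1)c1c(F)cc(Br)cc1F | intermediate
10 | (±)-2-(benzyloxy)-1-[3-(benzyloxy)-4-bromophenyl]-3-(4-bromo-2,6-difluorophenyl)propane-1,3-dione (labile C2 centre, racemic) | O=C(c1ccc(Br)c(OCc2ccccc2)c1)C(OCc1ccccc1)C(=O)c1c(F)cc(Br)cc1F | intermediate
11 | benzyl alcohol | OCc1ccccc1 | starting material
12 | 3-(benzyloxy)-2-[3-(benzyloxy)-4-bromophenyl]-7-bromo-5-fluoro-4H-chromen-4-one | O=c1c(OCc2ccccc2)c(-c2ccc(Br)c(OCc3ccccc3)c2)oc2cc(Br)cc(F)c12 | intermediate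
13 | 3,5-bis(benzyloxy)-2-[3-(benzyloxy)-4-bromophenyl]-7-bromo-4H-chromen-4-one (key-step precursor) | O=c1c(OCc2ccccc2)c(-c2ccc(Br)c(OCc3ccccc3)c2)oc2cc(Br)cc(OCc3ccccc3)c12 | intermediate
14 | 3,5-bis(benzyloxy)-2-[3-(benzyloxy)-4-(pinacolboryl)phenyl]-7-(pinacolboryl)-4H-chromen-4-one | O=c1c(OCc2ccccc2)c(-c2ccc(B3OC(C)(C)C(C)(C)O3)c(OCc3ccccc3)c2)oc2cc(B3OC(C)(C)C(C)(C)O3)cc(OCc3ccccc3)c12 | intermediate
15 | 3,5,3'-tri-O-benzylquercetin (key-step product) | O=c1c(OCc2ccccc2)c(-c2ccc(O)c(OCc3ccccc3)c2)oc2cc(O)cc(OCc3ccccc3)c12 | intermediate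
16 | bis(pyridinium) 3,5,3'-tri-O-benzylquercetin 7,4'-disulfate | O=c1c(OCc2ccccc2)c(-c2ccc(OS(=O)(=O)[O-])c(OCc3ccccc3)c2)oc2cc(OS(=O)(=O)[O-])cc(OCc3ccccc3)c12.c1cc[nH+]cc1.c1cc[nH+]cc1 | intermediate
17 | disodium 3,5,3'-tri-O-benzylquercetin 7,4'-disulfate | O=c1c(OCc2ccccc2)c(-c2ccc(OS(=O)(=O)[O-])c(OCc3ccccc3)c2)oc2cc(OS(=O)(=O)[O-])cc(OCc3ccccc3)c12.[Na+].[Na+] | intermediate
18 | disodium quercetin 7,4'-disulfate | O=c1c(O)c(-c2ccc(OS(=O)(=O)[O-])c(O)c2)oc2cc(OS(=O)(=O)[O-])cc(O)c12.[Na+].[Na+] | intermediate
19 | 3',5-dihydroxy-4',7-bis(sulfooxy)flavonol (achiral) | O=c1c(O)c(-c2ccc(OS(=O)(=O)O)c(O)c2)oc2cc(OS(=O)(=O)O)cc(O)c12 | target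

Total step count: 7. Longest linear sequence: 6 steps (1 → 3 → 10 → 13 → 15 → 17 → 19; the branch from 4 through 7 is equally long).

Steps most likely to fail

Step 5. Several processes could spoil this step:
- Oxidative addition at C4'–Br, which is crowded by the ortho benzyloxy group, may lag behind that at C7–Br.
- The C4'–Pd species may arylate the neighbouring benzyl ring.
- Hydrodebromination or protodeboronation may erase a coded site before oxidation.

The fallback sets out from 13 and forms the same two C–O bonds by direct palladium-catalysed C–O coupling with a hydroxide surrogate. The conditions would be (E)-benzaldoxime (3 equiv), tBuBrettPhos Pd G3 and Cs2CO3 in DMF at 80 °C. They should give the bis(O-aryl benzaldoxime ether) F1. Under the same base F1 fragments by elimination to the two phenoxides, and mild acidification returns the route at 15.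

Step 3. The ambident enolate may be acylated on oxygen instead of carbon, or the product may be acylated a second time.

The fallback sets out from 7 and replaces acylation by aldol addition and oxidation.
- Commercial 4-bromo-3-hydroxybenzaldehyde (O=Cc1ccc(Br)c(O)c1) is benzylated (BnBr, K2CO3, DMF) to 3-(benzyloxy)-4-bromobenzaldehyde F2.
- Enolate 9 (LiHMDS, THF, −78 °C, cold quench) adds to F2, which can only capture the enolate productively at carbon. This gives the β-hydroxy ketone F3 as a mixture of diastereomers, whose configuration is irrelevant.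
- Dess–Martin oxidation of F3 in CH2Cl2 rejoins the route at 10.

Step 7. Residues from the sulfation may deactivate the catalyst, so that protecting groups are lost only in part. The sulfate esters may also solvolyse while the acid form is being concentrated.

The fallback sets out from 15 and carries the sulfates in masked, neutral form.
- 2,2,2-Trichloroethyl chlorosulfate (ClS(=O)(=O)OCC(Cl)(Cl)Cl) with Et3N and DMAP in THF (0 °C → rt) should give the 7,4'-bis(2,2,2-trichloroethyl sulfate) F4, which can be purified on ordinary silica.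
- Transfer hydrogenolysis (Pd/C, HCO2NH4, MeOH) removes the three benzyl ethers and both trichloroethyl groups in one buffered operation, giving diammonium quercetin 7,4'-disulfate F5.
- A brief cold pass of F5 through the H+ resin, followed by freeze-drying, arrives at 19.

Further compounds
F1 | step 5 | 3,5-bis(benzyloxy)-2-{3-(benzyloxy)-4-[(E)-(benzylideneamino)oxy]phenyl}-7-[(E)-(benzylideneamino)oxy]-4H-chromen-4-one | O=c1c(OCc2ccccc2)c(-c2ccc(O/N=C/c3ccccc3)c(OCc3ccccc3)c2)oc2cc(O/N=C/c3ccccc3)cc(OCc3ccccc3)c12
F2 | step 3 | 3-(benzyloxy)-4-bromobenzaldehyde | O=Cc1ccc(Br)c(OCc2ccccc2)c1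
F3 | step 3 | 2-(benzyloxy)-3-[3-(benzyloxy)-4-bromophenyl]-1-(4-bromo-2,6-difluorophenyl)-3-hydroxypropan-1-one (racemic mixture of diastereomers) | O=C(c1c(F)cc(Br)cc1F)C(OCc1ccccc1)C(O)c1ccc(Br)c(OCc2ccccc2)c1
F4 | step 7 | 3,5,3'-tri-O-benzylquercetin 7,4'-bis(2,2,2-trichloroethyl sulfate) | O=c1c(OCc2ccccc2)c(-c2ccc(OS(=O)(=O)OCC(Cl)(Cl)Cl)c(OCc3ccccc3)c2)oc2cc(OS(=O)(=O)OCC(Cl)(Cl)Cl)cc(OCc3ccccc3)c12
F5 | step 7 | diammonium quercetin 7,4'-disulfate | O=c1c(O)c(-c2ccc(OS(=O)(=O)[O-])c(O)c2)oc2cc(OS(=O)(=O)[O-])cc(O)c12.[NH4+].[NH4+]
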